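The vinylic carbon C4 of ring B (the cyclohexene ring bearing the hydroxylated side chain) is treated as a latent ketone, so that the C3–C4 bond of the C3H2–C4H=C5(CH3) array becomes the acyl–alkyl bond of a 2-methylcyclohex-2-enone. The key step joins two electrophilic carbons by polarity reversal: iodine–lithium exchange at C3 of an acyclic (Z)-iodo enoate (C1 quaternary, C2 set by Evans alkylation) and attack on ester carbon C4 close the ring. The C4 oxygen then relays chirality: 1,2-reduction and a [2,3]-Wittig–Still shift set C6, place the C4=C5 alkene and deliver C7. The same enone serves ring A; two Julia–Kocienski olefinations of crocetindialdehyde build the polyene.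

Key step: step 7

Remark: ring atoms are referred to by carotenoid numbering (C1 = CMe2, C2 = CH bearing the C5 side chain, C3 = CH2, C4 = vinylic CH, C5 = methyl-bearing alkene carbon, C6 = CH bearing the chain, C7 = first chain carbon; ring A carries the prenyl group, ring B the hydroxylated one), and compounds 1, 2, 5, 10, 19, 23 and all-E crocetindialdehyde 32 are taken as commercially available.

**Common part (steps 1–7)**

Step 1
Reactants: 1 2,2-dimethylsuccinic anhydride (3,3-dimethyloxolane-2,5-dione); 2 (4R)-4-benzyl-1,3-oxazolidin-2-one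
Product: 4 methyl 4-[(4R)-4-benzyl-2-oxo-1,3-oxazolidin-3-yl]-2,2-dimethyl-4-oxobutanoate, via lithium carboxylate 3 (not isolated)
Conditions: n-BuLi, THF, −78 °C; 1, −78 → 0 °C; then MeI, DMF, rt
Reagents that add atoms: iodomethane, CI
Why: N-acylation of the lithiated oxazolidinone by the anhydride at its less hindered, CH2-flanked carbonyl, followed by O-methylation of the lithium carboxylate in the same flask; no stereocentre is formed.

Step 2
Reactants: 4 methyl 4-[(4R)-4-benzyl-2-oxo-1,3-oxazolidin-3-yl]-2,2-dimethyl-4-oxobutanoate; 5 1-bromo-3-methylbut-2-ene (prenyl bromide)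
Product: 6 methyl (3R)-3-{[(4R)-4-benzyl-2-oxo-1,3-oxazolidin-3-yl]carbonyl}-2,2,6-trimethylhept-5-enoate
Conditions: NaN(SiMe3)2, THF, −78 °C; then 5, −78 → −20 °C
Reagents that add atoms: none
Why: Evans alkylation, in which the chelated (Z)-sodium enolate is alkylated by the allylic bromide on the face opposite the benzyl group and so sets C2 (the ester on the quaternary carbon has no α-hydrogen).

Step 3
Reactants: 6 methyl (3R)-3-{[(4R)-4-benzyl-2-oxo-1,3-oxazolidin-3-yl]carbonyl}-2,2,6-trimethylhept-5-enoate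
Product: 8 (4R)-3,3-dimethyl-4-(3-methylbut-2-en-1-yl)oxolan-2-one, via hydroxy ester 7 (not isolated)
Conditions: LiBH4, MeOH (1 equiv), THF, 0 °C; then pyridinium p-toluenesulfonate (cat.), CH2Cl2, rt
Reagents that add atoms: none
Why: Reductive cleavage of the imide to the primary alcohol (C3), which lactonises onto the neighbouring hindered methyl ester in a 5-exo closure favoured by the gem-dimethyl group; C2 is untouched and the auxiliary is recovered.

Step 4
Reactants: 8 (4R)-3,3-dimethyl-4-(3-methylbut-2-en-1-yl)oxolan-2-one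
Product: 9 (4R)-3,3-dimethyl-4-(3-methylbut-2-en-1-yl)oxolan-2-ol (both anomers)
Conditions: i-Bu2AlH, CH2Cl2, −78 °C
Reagents that add atoms: none
Why: Partial reduction of the hindered lactone, which should stop at the lactol because the tetrahedral aluminium alkoxide is stable at low temperature.

Step 5
Reactants: 9 (4R)-3,3-dimethyl-4-(3-methylbut-2-en-1-yl)oxolan-2-ol; 10 ethyl 2-[bis(2,2,2-trifluoroethoxy)phosphoryl]propanoate
Product: 11 ethyl (2Z,5R)-5-(hydroxymethyl)-2,4,4,8-tetramethylnona-2,7-dienoate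
Conditions: KN(SiMe3)2, 18-crown-6, THF, −78 → −20 °C
Reagents that add atoms: none
Why: Still–Gennari variant of the Horner–Wadsworth–Emmons olefination on the open hydroxy-aldehyde form of the lactol, where the electron-poor phosphonate should give the (Z)-trisubstituted enoate under kinetic control and so place ester carbon C4 cis to C1.

Step 6
Reactants: 11 ethyl (2Z,5R)-5-(hydroxymethyl)-2,4,4,8-tetramethylnona-2,7-dienoate
Product: 12 ethyl (2Z,5R)-5-(iodomethyl)-2,4,4,8-tetramethylnona-2,7-dienoate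
Conditions: I2, PPh3, imidazole, CH2Cl2, 0 °C
Reagents that add atoms: iodine, II
Why: Appel iodination of the primary alcohol (SN2 on the alkoxyphosphonium ion) under neutral conditions that leave the (Z)-enoate and the prenyl group untouched.

Step 7
Reactants: 12 ethyl (2Z,5R)-5-(iodomethyl)-2,4,4,8-tetramethylnona-2,7-dienoate
Product: 15 (5S)-2,4,4-trimethyl-5-(3-methylbut-2-en-1-yl)cyclohex-2-en-1-one, via alkyllithium 13 (not isolated), via lithium hemiketal alkoxide 14 (not isolated)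
Conditions: t-BuLi (2 equiv), Et2O–pentane, −78 → −20 °C; then H2O
Reagents that add atoms: none
Why: Iodine–lithium exchange at C3 is much faster than addition of t-BuLi to the ester at −78 °C and gives primary alkyllithium 13, whose carbanion attacks the ester carbonyl C4, held cis by the (Z)-alkene, to give lithium hemiketal 14, which collapses to the enone on warming and work-up. The closest known reaction type is the halogen–lithium-exchange-initiated intramolecular acylation of halo esters to cyclic ketones (Parham-type cyclisation). The six-membered ring closes in the 6-exo-trig mode at the carbonyl carbon, helped by the gem-dimethyl group at C1 and the cis alkene. No stereocentre is created in 15: the hemiketal centre of 14 is lost, and C2, set in step 2, is β to the new carbonyl and cannot epimerise. The step needs exchange to outrun carbonyl addition by t-BuLi and carbonyl attack to outrun conjugate attack; the first is secured by temperature and stoichiometry (the second equivalent is consumed by t-BuI), the second by geometry, since attack at the β-carbon C6 would form a four-membered ring.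

**Ring B branch (steps 8–14)**

Step 8
Reactants: 15 (5S)-2,4,4-trimethyl-5-(3-methylbut-2-en-1-yl)cyclohex-2-en-1-one
Product: 16 (5S)-5-[(2E)-4-hydroxy-3-methylbut-2-en-1-yl]-2,4,4-trimethylcyclohex-2-en-1-one
Conditions: SeO2 (0.5 equiv), t-BuOOH, salicylic acid (cat.), CH2Cl2, rt
Reagents that add atoms: selenium dioxide, O=[Se]=O (oxygen carrier); tert-butyl hydroperoxide, CC(C)(C)OO (terminal oxidant)
Why: Allylic oxidation (ene reaction, then [2,3]-shift of the allylseleninic acid) should take place at the (E)-methyl of the electron-rich prenyl alkene and give the (E)-allylic alcohol, the electron-poor enone alkene reacting much more slowly.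

Step 9
Reactants: 16 (5S)-5-[(2E)-4-hydroxy-3-methylbut-2-en-1-yl]-2,4,4-trimethylcyclohex-2-en-1-one
Product: 17 (5S)-5-[(2E)-4-{[tert-butyl(dimethyl)silyl]oxy}-3-methylbut-2-en-1-yl]-2,4,4-trimethylcyclohex-2-en-1-one
Conditions: t-BuMe2SiCl, imidazole, DMF, rt
Reagents that add atoms: tert-butyldimethylsilyl chloride, CC(C)(C)[Si](C)(C)Cl
Why: Silylation of the primary allylic alcohol, so that only the ring hydroxyl is free in steps 11 and 12.

Step 10
Reactants: 17 (5S)-5-[(2E)-4-{[tert-butyl(dimethyl)silyl]oxy}-3-methylbut-2-en-1-yl]-2,4,4-trimethylcyclohex-2-en-1-one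
Product: 18 (1S,5S)-5-[(2E)-4-{[tert-butyl(dimethyl)silyl]oxy}-3-methylbut-2-en-1-yl]-2,4,4-trimethylcyclohex-2-en-1-ol
Conditions: (R)-2-methyl-CBS-oxazaborolidine, catecholborane, toluene, −78 °C
Reagents that add atoms: none
Why: Corey–Bakshi–Shibata reduction, in which the (R)-oxazaborolidine (the methyl-bearing alkene carbon acting as the large group) should deliver hydride by reagent control to give the (1S)-alcohol, hydroxyl trans to the C2 side chain.

Step 11
Reactants: 18 (1S,5S)-5-[(2E)-4-{[tert-butyl(dimethyl)silyl]oxy}-3-methylbut-2-en-1-yl]-2,4,4-trimethylcyclohex-2-en-1-ol; 19 tributyl(iodomethyl)stannane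
Product: 20 tributyl[({(1S,5S)-5-[(2E)-4-{[tert-butyl(dimethyl)silyl]oxy}-3-methylbut-2-en-1-yl]-2,4,4-trimethylcyclohex-2-en-1-yl}oxy)methyl]stannane
Conditions: KH, 18-crown-6 (cat.), THF, 0 °C → rt
Reagents that add atoms: none
Why: Williamson etherification of the potassium alkoxide with the reactive iodomethylstannane, with retention at the carbinol carbon.

Step 12
Reactants: 20 tributyl[({(1S,5S)-5-[(2E)-4-{[tert-butyl(dimethyl)silyl]oxy}-3-methylbut-2-en-1-yl]-2,4,4-trimethylcyclohex-2-en-1-yl}oxy)methyl]stannane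
Product: 22 {(1S,5R)-5-[(2E)-4-{[tert-butyl(dimethyl)silyl]oxy}-3-methylbut-2-en-1-yl]-2,6,6-trimethylcyclohex-2-en-1-yl}methanol, via lithiomethyl ether 21 (not isolated)
Conditions: n-BuLi, THF, −78 → −20 °C; then H2O
Reagents that add atoms: none
Why: Tin–lithium exchange gives the α-alkoxymethyllithium, whose [2,3]-Wittig–Still rearrangement delivers the CH2O unit suprafacially from the pseudo-axial C4–O bond to C6, so that C6 is set trans to the C2 side chain, the alkene moves to C4=C5 and the oxygen ends on C7.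

Step 13
Reactants: 22 {(1S,5R)-5-[(2E)-4-{[tert-butyl(dimethyl)silyl]oxy}-3-methylbut-2-en-1-yl]-2,6,6-trimethylcyclohex-2-en-1-yl}methanol; 23 1-phenyl-1H-tetrazole-5-thiol
Product: 24 5-[({(1S,5R)-5-[(2E)-4-{[tert-butyl(dimethyl)silyl]oxy}-3-methylbut-2-en-1-yl]-2,6,6-trimethylcyclohex-2-en-1-yl}methyl)sulfanyl]-1-phenyl-1H-tetrazole
Conditions: PPh3, diisopropyl azodicarboxylate, THF, 0 °C → rt
Reagents that add atoms: none
Why: Mitsunobu thioetherification of the primary alcohol by the acidic tetrazolethiol; the stereocentres are not involved.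

Step 14
Reactants: 24 5-[({(1S,5R)-5-[(2E)-4-{[tert-butyl(dimethyl)silyl]oxy}-3-methylbut-2-en-1-yl]-2,6,6-trimethylcyclohex-2-en-1-yl}methyl)sulfanyl]-1-phenyl-1H-tetrazole
Product: 25 5-[({(1S,5R)-5-[(2E)-4-{[tert-butyl(dimethyl)silyl]oxy}-3-methylbut-2-en-1-yl]-2,6,6-trimethylcyclohex-2-en-1-yl}methyl)sulfonyl]-1-phenyl-1H-tetrazole
Conditions: (NH4)6Mo7O24·4H2O (cat.), 30% aq. H2O2, EtOH, 0 °C → rt
Reagents that add atoms: hydrogen peroxide, OO
Why: Molybdate-catalysed peroxide oxidation of the sulfide to the sulfone, conditions under which trisubstituted alkenes and the silyl ether should survive.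

**Ring A branch (steps 15–19)**

Step 15
Reactants: 15 (5S)-2,4,4-trimethyl-5-(3-methylbut-2-en-1-yl)cyclohex-2-en-1-one
Product: 26 (1R,5S)-2,4,4-trimethyl-5-(3-methylbut-2-en-1-yl)cyclohex-2-en-1-ol
Conditions: NaBH4, CeCl3·7H2O, MeOH, −78 → 0 °C
Reagents that add atoms: none
Why: Luche 1,2-reduction, where axial hydride delivery to the half-chair with the C2 side chain pseudo-equatorial should give the cis (1R) allylic alcohol by substrate control.

Step 16
Reactants: 26 (1R,5S)-2,4,4-trimethyl-5-(3-methylbut-2-en-1-yl)cyclohex-2-en-1-ol; 19 tributyl(iodomethyl)stannane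
Product: 27 tributyl[({(1R,5S)-2,4,4-trimethyl-5-(3-methylbut-2-en-1-yl)cyclohex-2-en-1-yl}oxy)methyl]stannane
Conditions: KH, 18-crown-6 (cat.), THF, 0 °C → rt
Reagents that add atoms: none
Why: Williamson etherification of the potassium alkoxide, as in step 11.

Step 17
Reactants: 27 tributyl[({(1R,5S)-2,4,4-trimethyl-5-(3-methylbut-2-en-1-yl)cyclohex-2-en-1-yl}oxy)methyl]stannane
Product: 29 [(1R,5S)-2,6,6-trimethyl-5-(3-methylbut-2-en-1-yl)cyclohex-2-en-1-yl]methanol, via lithiomethyl ether 28 (not isolated)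
Conditions: n-BuLi, THF, −78 → −20 °C; then H2O
Reagents that add atoms: none
Why: The same [2,3]-Wittig–Still rearrangement, whose suprafacial delivery from the cis C4–O bond sets C6 cis to the prenyl group through the half-chair conformer with a pseudo-axial C–O bond.

Step 18
Reactants: 29 [(1R,5S)-2,6,6-trimethyl-5-(3-methylbut-2-en-1-yl)cyclohex-2-en-1-yl]methanol; 23 1-phenyl-1H-tetrazole-5-thiol
Product: 30 1-phenyl-5-({[(1R,5S)-2,6,6-trimethyl-5-(3-methylbut-2-en-1-yl)cyclohex-2-en-1-yl]methyl}sulfanyl)-1H-tetrazole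
Conditions: PPh3, diisopropyl azodicarboxylate, THF, 0 °C → rt
Reagents that add atoms: none
Why: Mitsunobu thioetherification of the primary alcohol, as in step 13.

Step 19
Reactants: 30 1-phenyl-5-({[(1R,5S)-2,6,6-trimethyl-5-(3-methylbut-2-en-1-yl)cyclohex-2-en-1-yl]methyl}sulfanyl)-1H-tetrazole
Product: 31 1-phenyl-5-({[(1R,5S)-2,6,6-trimethyl-5-(3-methylbut-2-en-1-yl)cyclohex-2-en-1-yl]methyl}sulfonyl)-1H-tetrazole
Conditions: (NH4)6Mo7O24·4H2O (cat.), 30% aq. H2O2, EtOH, 0 °C → rt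
Reagents that add atoms: hydrogen peroxide, OO
Why: Molybdate-catalysed oxidation of the sulfide to the sulfone, as in step 14.

**Assembly (steps 20–22)**

Step 20
Reactants: 31 1-phenyl-5-({[(1R,5S)-2,6,6-trimethyl-5-(3-methylbut-2-en-1-yl)cyclohex-2-en-1-yl]methyl}sulfonyl)-1H-tetrazole; 32 (2E,4E,6E,8E,10E,12E,14E)-2,6,11,15-tetramethylhexadeca-2,4,6,8,10,12,14-heptaenedial (crocetindialdehyde)
Product: 33 (2E,4E,6E,8E,10E,12E,14E,16E)-2,6,11,15-tetramethyl-17-[(1R,5S)-2,6,6-trimethyl-5-(3-methylbut-2-en-1-yl)cyclohex-2-en-1-yl]heptadeca-2,4,6,8,10,12,14,16-octaenal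
Conditions: KN(SiMe3)2, THF, −78 °C; then 32 (3 equiv), −78 °C → rt; dark, argon
Reagents that add atoms: none
Why: Julia–Kocienski olefination (addition of the sulfonyl carbanion to one aldehyde, Smiles rearrangement, loss of SO2 and tetrazololate) should give the (E)-C7=C8 alkene, the excess of dialdehyde suppressing double olefination.

Step 21
Reactants: 33 (2E,4E,6E,8E,10E,12E,14E,16E)-2,6,11,15-tetramethyl-17-[(1R,5S)-2,6,6-trimethyl-5-(3-methylbut-2-en-1-yl)cyclohex-2-en-1-yl]heptadeca-2,4,6,8,10,12,14,16-octaenal; 25 5-[({(1S,5R)-5-[(2E)-4-{[tert-butyl(dimethyl)silyl]oxy}-3-methylbut-2-en-1-yl]-2,6,6-trimethylcyclohex-2-en-1-yl}methyl)sulfonyl]-1-phenyl-1H-tetrazole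
Product: 34 tert-butyldimethylsilyl ether of (2S,6R,2′R,6′S)-2-(3-methylbut-2-en-1-yl)-2′-[(2E)-4-hydroxy-3-methylbut-2-en-1-yl]-ε,ε-carotene (all-E)
Conditions: KN(SiMe3)2, THF, −78 °C (25); then 33, −78 °C → rt; dark, argon
Reagents that add atoms: none
Why: Second Julia–Kocienski olefination, forming the (E)-C7′=C8′ alkene and completing the C50 skeleton without touching the C6 and C6′ stereocentres, which are not acidic.

Step 22
Reactants: 34 tert-butyldimethylsilyl ether of the target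
Product: 35 (2S,6R,2′R,6′S)-2-(3-methylbut-2-en-1-yl)-2′-[(2E)-4-hydroxy-3-methylbut-2-en-1-yl]-ε,ε-carotene (all-E; CNP0304855.1)
Conditions: Bu4NF, AcOH, THF, 0 °C → rt; dark, argon
Reagents that add atoms: none
Why: Fluoride cleavage of the primary allylic silyl ether under buffered conditions that the polyene should tolerate.

**Compound list**

1 | 2,2-dimethylsuccinic anhydride | CC1(C)CC(=O)OC1=O | starting material
2 | (4R)-4-benzyl-1,3-oxazolidin-2-one | O=C1N[C@H](Cc2ccccc2)CO1 | starting material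
3 | lithium 4-[(4R)-4-benzyl-2-oxo-1,3-oxazolidin-3-yl]-2,2-dimethyl-4-oxobutanoate | [Li+].[O-]C(=O)C(C)(C)CC(=O)N1C(=O)OC[C@H]1Cc2ccccc2 | intermediate
4 | methyl 4-[(4R)-4-benzyl-2-oxo-1,3-oxazolidin-3-yl]-2,2-dimethyl-4-oxobutanoate | COC(=O)C(C)(C)CC(=O)N1C(=O)OC[C@H]1Cc2ccccc2 | intermediate
5 | 1-bromo-3-methylbut-2-ene | CC(C)=CCBr | starting material
6 | methyl (3R)-3-{[(4R)-4-benzyl-2-oxo-1,3-oxazolidin-3-yl]carbonyl}-2,2,6-trimethylhept-5-enoate | COC(=O)C(C)(C)[C@@H](CC=C(C)C)C(=O)N1C(=O)OC[C@H]1Cc2ccccc2 | intermediate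
7 | methyl (3R)-3-(hydroxymethyl)-2,2,6-trimethylhept-5-enoate | COC(=O)C(C)(C)[C@@H](CC=C(C)C)CO | intermediate
8 | (4R)-3,3-dimethyl-4-(3-methylbut-2-en-1-yl)oxolan-2-one | CC(C)=CC[C@H]1COC(=O)C1(C)C | intermediate
9 | (4R)-3,3-dimethyl-4-(3-methylbut-2-en-1-yl)oxolan-2-ol (both anomers) | CC(C)=CC[C@H]1COC(O)C1(C)C | intermediate
10 | ethyl 2-[bis(2,2,2-trifluoroethoxy)phosphoryl]propanoate | CCOC(=O)C(C)P(=O)(OCC(F)(F)F)OCC(F)(F)F | starting material
11 | ethyl (2Z,5R)-5-(hydroxymethyl)-2,4,4,8-tetramethylnona-2,7-dienoate | CCOC(=O)/C(C)=C\C(C)(C)[C@@H](CC=C(C)C)CO | intermediate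
12 | ethyl (2Z,5R)-5-(iodomethyl)-2,4,4,8-tetramethylnona-2,7-dienoate | CCOC(=O)/C(C)=C\C(C)(C)[C@@H](CC=C(C)C)CI | intermediate
13 | alkyllithium from 12 (lithium in place of iodine at C3) | CCOC(=O)/C(C)=C\C(C)(C)[C@@H](CC=C(C)C)C[Li] | intermediate
14 | lithium (5S)-1-ethoxy-2,4,4-trimethyl-5-(3-methylbut-2-en-1-yl)cyclohex-2-en-1-olate | [Li+].CCOC1([O-])C[C@H](CC=C(C)C)C(C)(C)C=C1C | intermediate
15 | (5S)-2,4,4-trimethyl-5-(3-methylbut-2-en-1-yl)cyclohex-2-en-1-one | CC1=CC(C)(C)[C@@H](CC=C(C)C)CC1=O | intermediate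
16 | (5S)-5-[(2E)-4-hydroxy-3-methylbut-2-en-1-yl]-2,4,4-trimethylcyclohex-2-en-1-one | CC1=CC(C)(C)[C@@H](C/C=C(\C)CO)CC1=O | intermediate
17 | (5S)-5-[(2E)-4-{[tert-butyl(dimethyl)silyl]oxy}-3-methylbut-2-en-1-yl]-2,4,4-trimethylcyclohex-2-en-1-one | CC1=CC(C)(C)[C@@H](C/C=C(\C)CO[Si](C)(C)C(C)(C)C)CC1=O | intermediate
18 | (1S,5S)-5-[(2E)-4-{[tert-butyl(dimethyl)silyl]oxy}-3-methylbut-2-en-1-yl]-2,4,4-trimethylcyclohex-2-en-1-ol | CC1=CC(C)(C)[C@@H](C/C=C(\C)CO[Si](C)(C)C(C)(C)C)C[C@@H]1O | intermediate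
19 | tributyl(iodomethyl)stannane | CCCC[Sn](CCCC)(CCCC)CI | starting material
20 | tributyl[({(1S,5S)-5-[(2E)-4-{[tert-butyl(dimethyl)silyl]oxy}-3-methylbut-2-en-1-yl]-2,4,4-trimethylcyclohex-2-en-1-yl}oxy)methyl]stannane | CC1=CC(C)(C)[C@@H](C/C=C(\C)CO[Si](C)(C)C(C)(C)C)C[C@@H]1OC[Sn](CCCC)(CCCC)CCCC | intermediate
21 | lithiomethyl ether of 18 | CC1=CC(C)(C)[C@@H](C/C=C(\C)CO[Si](C)(C)C(C)(C)C)C[C@@H]1OC[Li] | intermediate
22 | {(1S,5R)-5-[(2E)-4-{[tert-butyl(dimethyl)silyl]oxy}-3-methylbut-2-en-1-yl]-2,6,6-trimethylcyclohex-2-en-1-yl}methanol | OC[C@H]1C(C)=CC[C@H](C/C=C(\C)CO[Si](C)(C)C(C)(C)C)C1(C)C | intermediate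
23 | 1-phenyl-1H-tetrazole-5-thiol | Sc1nnnn1-c2ccccc2 | starting material
24 | 5-[({(1S,5R)-5-[(2E)-4-{[tert-butyl(dimethyl)silyl]oxy}-3-methylbut-2-en-1-yl]-2,6,6-trimethylcyclohex-2-en-1-yl}methyl)sulfanyl]-1-phenyl-1H-tetrazole | c1ccccc1-n2nnnc2SC[C@H]3C(C)=CC[C@H](C/C=C(\C)CO[Si](C)(C)C(C)(C)C)C3(C)C | intermediate
25 | 5-[({(1S,5R)-5-[(2E)-4-{[tert-butyl(dimethyl)silyl]oxy}-3-methylbut-2-en-1-yl]-2,6,6-trimethylcyclohex-2-en-1-yl}methyl)sulfonyl]-1-phenyl-1H-tetrazole | O=S(=O)(C[C@H]1C(C)=CC[C@H](C/C=C(\C)CO[Si](C)(C)C(C)(C)C)C1(C)C)c2nnnn2-c3ccccc3 | intermediate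
26 | (1R,5S)-2,4,4-trimethyl-5-(3-methylbut-2-en-1-yl)cyclohex-2-en-1-ol | CC1=CC(C)(C)[C@@H](CC=C(C)C)C[C@H]1O | intermediate
27 | tributyl[({(1R,5S)-2,4,4-trimethyl-5-(3-methylbut-2-en-1-yl)cyclohex-2-en-1-yl}oxy)methyl]stannane | CC1=CC(C)(C)[C@@H](CC=C(C)C)C[C@H]1OC[Sn](CCCC)(CCCC)CCCC | intermediate
28 | lithiomethyl ether of 26 | CC1=CC(C)(C)[C@@H](CC=C(C)C)C[C@H]1OC[Li] | intermediate
29 | [(1R,5S)-2,6,6-trimethyl-5-(3-methylbut-2-en-1-yl)cyclohex-2-en-1-yl]methanol | CC(C)=CC[C@H]1CC=C(C)[C@@H](CO)C1(C)C | intermediate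
30 | 1-phenyl-5-({[(1R,5S)-2,6,6-trimethyl-5-(3-methylbut-2-en-1-yl)cyclohex-2-en-1-yl]methyl}sulfanyl)-1H-tetrazole | CC(C)=CC[C@H]1CC=C(C)[C@@H](CSc2nnnn2-c3ccccc3)C1(C)C | intermediate
31 | 1-phenyl-5-({[(1R,5S)-2,6,6-trimethyl-5-(3-methylbut-2-en-1-yl)cyclohex-2-en-1-yl]methyl}sulfonyl)-1H-tetrazole | CC(C)=CC[C@H]1CC=C(C)[C@@H](CS(=O)(=O)c2nnnn2-c3ccccc3)C1(C)C | intermediate
32 | (2E,4E,6E,8E,10E,12E,14E)-2,6,11,15-tetramethylhexadeca-2,4,6,8,10,12,14-heptaenedial (crocetindialdehyde) | O=C/C(C)=C/C=C/C(C)=C/C=C/C=C(C)/C=C/C=C(C)/C=O | starting material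
33 | (2E,4E,6E,8E,10E,12E,14E,16E)-2,6,11,15-tetramethyl-17-[(1R,5S)-2,6,6-trimethyl-5-(3-methylbut-2-en-1-yl)cyclohex-2-en-1-yl]heptadeca-2,4,6,8,10,12,14,16-octaenal | CC(C)=CC[C@H]1CC=C(C)[C@@H](/C=C/C(C)=C/C=C/C(C)=C/C=C/C=C(C)/C=C/C=C(C)/C=O)C1(C)C | intermediate
34 | tert-butyldimethylsilyl ether of the target | CC(C)=CC[C@H]1CC=C(C)[C@@H](/C=C/C(C)=C/C=C/C(C)=C/C=C/C=C(C)/C=C/C=C(C)/C=C/[C@H]2C(C)=CC[C@H](C/C=C(\C)CO[Si](C)(C)C(C)(C)C)C2(C)C)C1(C)C | intermediate
35 | (2S,6R,2′R,6′S)-2-(3-methylbut-2-en-1-yl)-2′-[(2E)-4-hydroxy-3-methylbut-2-en-1-yl]-ε,ε-carotene (all-E) | CC(C)=CC[C@H]1CC=C(C)[C@@H](/C=C/C(C)=C/C=C/C(C)=C/C=C/C=C(C)/C=C/C=C(C)/C=C/[C@H]2C(C)=CC[C@H](C/C=C(\C)CO)C2(C)C)C1(C)C | target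

**Step count and risks**

Total step count: 22. Longest linear sequence: 16 steps (steps 1–14, then 21 and 22).

Steps most likely to fail:

Step 7 (key ring closure). The alkyllithium may be quenched by proton transfer before it reaches the ester, t-BuLi may add to the enoate in competition with exchange, or the liberated enone may suffer over-addition. The fallback forms the same C3–C4 bond with a stabilised carbanion instead of an organolithium. It sets out from 12: displacement of iodide with PhSO2Na in DMF should give ethyl (2Z,5R)-2,4,4,8-tetramethyl-5-[(phenylsulfonyl)methyl]nona-2,7-dienoate F1. LiN(i-Pr)2 (2 equiv, THF, −78 → 0 °C) should then close the ring by intramolecular acylation of the α-sulfonyl carbanion to give (5R)-2,4,4-trimethyl-5-(3-methylbut-2-en-1-yl)-6-(phenylsulfonyl)cyclohex-2-en-1-one F2 (epimers at the sulfonyl-bearing carbon). Reductive desulfonylation with SmI2 in THF–MeOH at −78 °C brings the route back to 15.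

Step 5 (Z-olefination of the lactol). The hindered lactol may open too slowly, Z-selectivity may erode on warming, and the liberated hydroxyl may add in a conjugate sense to the new enoate. The fallback builds the (Z)-alkene as a vinyl iodide and introduces the ester carbon afterwards. It sets out from 9: Stork–Zhao-type Wittig reaction with Ph3P=C(I)CH3 (from ethyltriphenylphosphonium iodide, n-BuLi, I2, then NaN(SiMe3)2; THF, −78 °C) should give (2R)-2-[(3Z)-4-iodo-2-methylpent-3-en-2-yl]-5-methylhex-4-en-1-ol F3. Alkoxycarbonylation with retention of alkene geometry (Pd(PPh3)4 cat., CO, EtOH, Et3N) brings the route back to 11.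

Step 10 (reagent-controlled reduction). The substrate's own preference for the cis alcohol may override the catalyst in this mismatched case, and the borane may hydroborate the side-chain alkene. The fallback uses substrate control followed by inversion. It sets out from 17: Luche reduction (NaBH4, CeCl3·7H2O, MeOH) should give the cis alcohol (1R,5S)-5-[(2E)-4-{[tert-butyl(dimethyl)silyl]oxy}-3-methylbut-2-en-1-yl]-2,4,4-trimethylcyclohex-2-en-1-ol F4. Mitsunobu inversion with 4-nitrobenzoic acid (PPh3, diisopropyl azodicarboxylate) should give (1S,5S)-5-[(2E)-4-{[tert-butyl(dimethyl)silyl]oxy}-3-methylbut-2-en-1-yl]-2,4,4-trimethylcyclohex-2-en-1-yl 4-nitrobenzoate F5, and methanolysis (K2CO3, MeOH) brings the route back to 18.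

Further compounds
F1 | step 7 | ethyl (2Z,5R)-2,4,4,8-tetramethyl-5-[(phenylsulfonyl)methyl]nona-2,7-dienoate | CCOC(=O)/C(C)=C\C(C)(C)[C@@H](CC=C(C)C)CS(=O)(=O)c1ccccc1
F2 | step 7 | (5R)-2,4,4-trimethyl-5-(3-methylbut-2-en-1-yl)-6-(phenylsulfonyl)cyclohex-2-en-1-one (epimers at C6) | CC1=CC(C)(C)[C@@H](CC=C(C)C)C(S(=O)(=O)c2ccccc2)C1=O
F3 | step 5 | (2R)-2-[(3Z)-4-iodo-2-methylpent-3-en-2-yl]-5-methylhex-4-en-1-ol | C/C(I)=C/C(C)(C)[C@@H](CC=C(C)C)CO
F4 | step 10 | (1R,5S)-5-[(2E)-4-{[tert-butyl(dimethyl)silyl]oxy}-3-methylbut-2-en-1-yl]-2,4,4-trimethylcyclohex-2-en-1-ol | CC1=CC(C)(C)[C@@H](C/C=C(\C)CO[Si](C)(C)C(C)(C)C)C[C@H]1O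
F5 | step 10 | (1S,5S)-5-[(2E)-4-{[tert-butyl(dimethyl)silyl]oxy}-3-methylbut-2-en-1-yl]-2,4,4-trimethylcyclohex-2-en-1-yl 4-nitrobenzoate | CC1=CC(C)(C)[C@@H](C/C=C(\C)CO[Si](C)(C)C(C)(C)C)C[C@@H]1OC(=O)c2ccc(cc2)[N+](=O)[O-]
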